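**Strategy.** The trans-decalin is disconnected at C4–C5 and C9–C10 (labdane numbering). This unfolds rings A and B into an acyclic (4E,8E)-dienyl malonate whose only stereocentre is the C6 silyl ether. One oxidative radical cascade closes ring A and ring B, sets C5, C9 and C10 from C6 and leaves the C8 exocyclic alkene. It exploits the C4 quaternary ester carbon, the C5/C10 ring fusion and the equatorial C6 oxygen of the decalin. The 6α-oxygen then sorts the two C4 esters by lactonisation, and the hydroperoxy butenolide chain is built out from C12.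

Key step: step 11

Remark (numbering): labdane locants are used: C1–C10 decalin, C11 and C12 on C9, C17 on C8, C18 the α and C19 the β carbon on C4, C20 on C10, then C13 with its methylene C16, C14 and C15; butenolide atoms are primed (C5′ is bonded to C15).

Remark (design): the C12 oxygen is carried as a benzyl ether and the malonate is attached after the organobarium step, because an ester at C12 or an acidic malonate C–H would consume an allylbarium reagent; no skeletal bond of the cyclisation substrate is changed.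

**Route**

Step 1
Reactants: 1 4-methylpent-3-en-1-ol
Product: 2 benzyl 4-methylpent-3-enyl ether
Conditions: NaH, BnBr, Bu4NI (cat.), THF, 0 °C to rt
Reagents that add atoms: benzyl bromide, BrCc1ccccc1
Why: Williamson etherification; the benzyl ether tolerates the organobarium, radical, enolate and saponification steps and is removed by hydrogenolysis once no alkene is left.

Step 2
Reactants: 2 benzyl 4-methylpent-3-enyl ether
Product: 3 (E)-5-(benzyloxy)-2-methylpent-2-en-1-ol
Conditions: SeO2 (0.5 equiv), t-BuOOH (2 equiv), salicylic acid (0.1 equiv), CH2Cl2, rt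
Reagents that add atoms: selenium dioxide, O=[Se]=O; tert-butyl hydroperoxide, CC(C)(C)OO
Why: SeO2 allylic oxidation (ene reaction then [2,3]-sigmatropic shift) hydroxylates the (E)-methyl group of the trisubstituted alkene, which fixes the later C8=C9 alkene as E.

Step 3
Reactants: 3 (E)-5-(benzyloxy)-2-methylpent-2-en-1-ol
Product: 5 benzyl (E)-5-chloro-4-methylpent-3-enyl ether, via mesylate 4 (not isolated)
Conditions: MsCl, 2,4,6-collidine, LiCl, DMF, 0 °C
Reagents that add atoms: lithium chloride, [Li+].[Cl-]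
Why: SN2 displacement of the allylic mesylate by chloride proceeds without allylic transposition, so the E geometry is kept.

Step 4
Reactants: 6 5-chloropent-1-yne
Product: 8 (E)-6-chloro-3-methylhex-2-en-1-ol, via alkenylalane 7 (not isolated)
Conditions: Me3Al (2 equiv), Cp2ZrCl2 (0.2 equiv), CH2Cl2, 0 °C to rt; n-BuLi, THF, −78 °C; (CH2O)n, −78 °C to rt; aq HCl
Reagents that add atoms: trimethylaluminium, C[Al](C)C; formaldehyde (as paraformaldehyde), C=O
Why: Negishi carboalumination adds methyl and aluminium syn across the alkyne and the alkenyl aluminate is trapped by formaldehyde, so the C5=C10 alkene should form as the E isomer only.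

Step 5
Reactants: 8 (E)-6-chloro-3-methylhex-2-en-1-ol
Product: 9 (E)-6-chloro-3-methylhex-2-enal
Conditions: MnO2 (activated), CH2Cl2, rt
Reagents that add atoms: none
Why: MnO2 oxidation is selective for allylic alcohols and does not isomerise the alkene.

Step 6
Reactants: 5 benzyl (E)-5-chloro-4-methylpent-3-enyl ether, 9 (E)-6-chloro-3-methylhex-2-enal
Product: 11 rac-(4E,8E)-11-(benzyloxy)-1-chloro-4,8-dimethylundeca-4,8-dien-6-ol, via allylbarium chloride 10 (not isolated)
Conditions: BaI2, lithium biphenylide (2 equiv), THF, rt; 5, −78 °C; then 9, −78 °C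
Reagents that add atoms: none
Why: α-selective 1,2-addition of an allylic barium reagent to an aldehyde keeps the alkene geometry and forms C6–C7; C6 forms racemic and is set in steps 7 and 8, and the alkyl chloride and benzyl ether are inert at −78 °C.

Step 7
Reactants: 11 rac-(4E,8E)-11-(benzyloxy)-1-chloro-4,8-dimethylundeca-4,8-dien-6-ol
Product: 12 (4E,8E)-11-(benzyloxy)-1-chloro-4,8-dimethylundeca-4,8-dien-6-one
Conditions: Dess–Martin periodinane, NaHCO3, CH2Cl2, 0 °C to rt
Reagents that add atoms: none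
Why: Dess–Martin oxidation under buffered conditions gives the ketone without moving the C8=C9 alkene into conjugation.

Step 8
Reactants: 12 (4E,8E)-11-(benzyloxy)-1-chloro-4,8-dimethylundeca-4,8-dien-6-one
Product: 13 (4E,6S,8E)-11-(benzyloxy)-1-chloro-4,8-dimethylundeca-4,8-dien-6-ol
Conditions: (R)-Me-CBS (0.3 equiv), catecholborane, toluene, −78 °C
Reagents that add atoms: none
Why: Corey–Bakshi–Shibata reduction in which the alkenyl side is the large group and the C7 methylene the small one, so the (R)-catalyst should deliver the 6S carbinol by 1,2-reduction.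

Step 9
Reactants: 13 (4E,6S,8E)-11-(benzyloxy)-1-chloro-4,8-dimethylundeca-4,8-dien-6-ol
Product: 14 (4E,6S,8E)-11-(benzyloxy)-6-(tert-butyldimethylsilyloxy)-1-chloro-4,8-dimethylundeca-4,8-diene
Conditions: TBSCl, imidazole, DMF, rt
Reagents that add atoms: tert-butyldimethylsilyl chloride, CC(C)(C)[Si](C)(C)Cl
Why: Silylation of the secondary allylic alcohol installs the bulky ether that later steers the cyclisation and survives the malonate alkylation.

Step 10
Reactants: 14 (4E,6S,8E)-11-(benzyloxy)-6-(tert-butyldimethylsilyloxy)-1-chloro-4,8-dimethylundeca-4,8-diene, 15 dimethyl malonate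
Product: 17 dimethyl 2-[(4E,6S,8E)-11-(benzyloxy)-6-(tert-butyldimethylsilyloxy)-4,8-dimethylundeca-4,8-dienyl]malonate, via sodium dimethyl malonate 16 (not isolated)
Conditions: NaH, 15 (3 equiv), NaI (cat.), DMF, 70 °C
Reagents that add atoms: none
Why: SN2 malonate alkylation of the primary chloride under Finkelstein catalysis, with excess malonate to suppress dialkylation.

Step 11
Reactants: 17 dimethyl 2-[(4E,6S,8E)-11-(benzyloxy)-6-(tert-butyldimethylsilyloxy)-4,8-dimethylundeca-4,8-dienyl]malonate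
Product: 18 dimethyl 12-(benzyloxy)-6α-(tert-butyldimethylsilyloxy)-13,14,15,16-tetranorlabd-8(17)-ene-18,19-dioate
Conditions: Mn(OAc)3·2H2O (2.2 equiv), Cu(OAc)2·H2O (1 equiv), NaOAc (2 equiv), degassed AcOH, 50 °C
Reagents that add atoms: none
Why: Trivalent manganese oxidises the malonate enolate to the electrophilic C4 radical, which adds 6-endo-trig to C5 (ring A); the tertiary C10 radical then adds 6-endo-trig to C9 (ring B) through a chair transition state, and divalent copper oxidises the tertiary C8 radical to the exocyclic alkene. The closest known reaction type is the Mn(OAc)3/Cu(OAc)2 oxidative free-radical polyene cyclisation of unsaturated malonates and β-keto esters. C5 is controlled by C6: allylic 1,3-strain with the C10 methyl holds H6 in the alkene plane and the radical attacks anti to C7 with the silyloxy group turned outward, which is the fold that leaves this group equatorial on ring B. C10 is set by equatorial closure of ring B on the ring A chair (trans fusion), and C9 by the E geometry of the C8=C9 alkene, which places C11 equatorial. The step needs 6-endo over 5-exo closure (secured by the methyl groups on C10 and C8), facial selectivity at C5 (secured by the C6 silyl ether) and exocyclic alkene formation (secured by copper-mediated oxidative elimination toward the less substituted alkene).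

Step 12
Reactants: 18 dimethyl 12-(benzyloxy)-6α-(tert-butyldimethylsilyloxy)-13,14,15,16-tetranorlabd-8(17)-ene-18,19-dioate
Product: 20 methyl 12-(benzyloxy)-13,14,15,16-tetranorlabd-8(17)-en-18,6α-olid-19-oate, via hydroxy diester 19 (not isolated)
Conditions: Bu4NF, THF, 0 to 40 °C
Reagents that add atoms: none
Why: Fluoride desilylation frees the 6α-alkoxide, which can reach only the α (equatorial, peri) ester and closes the γ-lactone by acyl substitution, so the two C4 esters are told apart by geometry.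

Step 13
Reactants: 20 methyl 12-(benzyloxy)-13,14,15,16-tetranorlabd-8(17)-en-18,6α-olid-19-oate
Product: 21 12-(benzyloxy)-13,14,15,16,19-pentanorlabd-8(17)-en-18,6α-olide
Conditions: LiCl, H2O, DMSO, 150 °C
Reagents that add atoms: none
Why: Krapcho dealkoxycarbonylation removes the β ester (chloride attacks its methyl group, the acyl-lactone carboxylate loses CO2), and the new C4–H must be β because C18 is tied to O6.

Step 14
Reactants: 21 12-(benzyloxy)-13,14,15,16,19-pentanorlabd-8(17)-en-18,6α-olide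
Product: 23 12-(benzyloxy)-13,14,15,16-tetranorlabd-8(17)-en-18,6α-olide, via lithium enolate 22 (not isolated)
Conditions: LiN(i-Pr)2, THF, −78 °C; MeI, −78 to −20 °C
Reagents that add atoms: iodomethane, CI
Why: Lactone enolate alkylation; the lactone bridge holds C18 on the α side, so methyl can enter only from the β face and the C4 quaternary centre (4β-methyl, 4α-carbonyl) is set by the ring.

Step 15
Reactants: 23 12-(benzyloxy)-13,14,15,16-tetranorlabd-8(17)-en-18,6α-olide
Product: 24 12-(benzyloxy)-8α-hydroxy-13,14,15,16-tetranorlabdan-18,6α-olide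
Conditions: Co(acac)2 (20 mol%), PhSiH3, O2 (1 atm), THF, rt
Reagents that add atoms: dioxygen, O=O
Why: Mukaiyama hydration (hydrogen-atom transfer to the methylene, then O2 capture) gives the Markovnikov tertiary alcohol; the C8 radical is trapped on the equatorial α face, away from the axial C10 methyl.

Step 16
Reactants: 24 12-(benzyloxy)-8α-hydroxy-13,14,15,16-tetranorlabdan-18,6α-olide
Product: 26 methyl 12-(benzyloxy)-6α,8α-dihydroxy-13,14,15,16-tetranorlabdan-18-oate, via potassium carboxylate 25 (not isolated)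
Conditions: KOH, MeOH/H2O, 70 °C; CO2 to pH 9, evaporate; MeI, DMF, rt
Reagents that add atoms: potassium hydroxide, [K+].[OH-]; iodomethane, CI
Why: Saponification opens the strained lactone and the carboxylate salt is O-methylated (SN2) without acidification, so the hydroxy acid cannot relactonise; no stereocentre is touched.

Step 17
Reactants: 26 methyl 12-(benzyloxy)-6α,8α-dihydroxy-13,14,15,16-tetranorlabdan-18-oate
Product: 27 methyl 12-(benzyloxy)-6α,8α-bis(triethylsilyloxy)-13,14,15,16-tetranorlabdan-18-oate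
Conditions: Et3SiOTf, 2,6-lutidine, CH2Cl2, −78 to 0 °C
Reagents that add atoms: triethylsilyl trifluoromethanesulfonate, CC[Si](CC)(CC)OS(=O)(=O)C(F)(F)F
Why: Silyl triflate silylation of the hindered secondary and the tertiary hydroxyl blocks relactonisation onto C18 and ether formation between O8 and C12 in the steps that follow.

Step 18
Reactants: 27 methyl 12-(benzyloxy)-6α,8α-bis(triethylsilyloxy)-13,14,15,16-tetranorlabdan-18-oate
Product: 28 methyl 12-hydroxy-6α,8α-bis(triethylsilyloxy)-13,14,15,16-tetranorlabdan-18-oate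
Conditions: H2 (1 atm), 10% Pd/C, EtOAc, rt
Reagents that add atoms: none
Why: Hydrogenolysis of the benzyl ether; no alkene is present and the silyl ethers and ester survive neutral conditions.

Step 19
Reactants: 28 methyl 12-hydroxy-6α,8α-bis(triethylsilyloxy)-13,14,15,16-tetranorlabdan-18-oate
Product: 29 methyl 12-iodo-6α,8α-bis(triethylsilyloxy)-13,14,15,16-tetranorlabdan-18-oate
Conditions: I2, PPh3, imidazole, THF, 0 °C to rt
Reagents that add atoms: iodine, II
Why: Appel-type iodination of the primary alcohol by SN2 on the alkoxyphosphonium ion, buffered by imidazole.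

Step 20
Reactants: 29 methyl 12-iodo-6α,8α-bis(triethylsilyloxy)-13,14,15,16-tetranorlabdan-18-oate
Product: 31 methyl 13-oxo-6α,8α-bis(triethylsilyloxy)-14,15-dinorlabdan-18-oate, via alkylzinc iodide 30 (not isolated)
Conditions: Zn dust (activated), LiCl, THF, 40 °C; then AcCl, Pd(PPh3)4 (5 mol%), THF, 0 °C to rt
Reagents that add atoms: acetyl chloride, CC(=O)Cl
Why: Zinc insertion into the primary iodide gives an ester-tolerant alkylzinc, and palladium-catalysed Negishi acylation attaches C13 and C16 as a methyl ketone.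

Step 21
Reactants: 31 methyl 13-oxo-6α,8α-bis(triethylsilyloxy)-14,15-dinorlabdan-18-oate
Product: 33 methyl 13-(trifluoromethylsulfonyloxy)-6α,8α-bis(triethylsilyloxy)-14,15-dinorlabd-13(16)-en-18-oate, via lithium enolate 32 (not isolated)
Conditions: LiN(i-Pr)2, THF, −78 °C; PhNTf2, −78 to 0 °C
Reagents that add atoms: N-phenylbis(trifluoromethanesulfonimide), O=S(=O)(N(c1ccccc1)S(=O)(=O)C(F)(F)F)C(F)(F)F
Why: Kinetic deprotonation of the methyl ketone at the methyl group and O-triflation give the 1,1-disubstituted enol triflate; the C4 ester has no α-hydrogen.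

Step 22
Reactants: 34 5-hydroxy-4-methylfuran-2(5H)-one
Product: 35 methyl (Z)-3-methyl-4-oxobut-2-enoate
Conditions: MeI, K2CO3, DMF, 0 °C to rt
Reagents that add atoms: iodomethane, CI
Why: Base opens the lactol to the (Z)-formyl carboxylate, and SN2 O-methylation gives the open aldehyde ester with the Z geometry needed for later ring closure.

Step 23
Reactants: 35 methyl (Z)-3-methyl-4-oxobut-2-enoate
Product: 37 (5S)-5-allyl-4-methylfuran-2(5H)-one, via hydroxy ester 36 (not isolated)
Conditions: (−)-Ipc2BOMe, CH2=CHCH2MgBr, Et2O, 0 °C to rt; then 35, −78 °C; HOCH2CH2NH2, rt; PPTS (cat.), CH2Cl2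
Reagents that add atoms: allylmagnesium bromide, C=CC[Mg]Br
Why: Brown allylation; the (−)-diisopinocampheyl reagent delivers allyl to the Si face of the aldehyde through a chair transition state, which sets C5′ as S, and the (Z)-γ-hydroxy ester lactonises to the butenolide.

Step 24
Reactants: 37 (5S)-5-allyl-4-methylfuran-2(5H)-one
Product: 38 2-[(2S)-3-methyl-5-oxo-2,5-dihydrofuran-2-yl]acetaldehyde
Conditions: O3, CH2Cl2, −78 °C; PPh3, −78 °C to rt
Reagents that add atoms: ozone, [O-][O+]=O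
Why: Ozonolysis is selective for the electron-rich terminal alkene over the conjugated butenolide alkene, and reductive work-up gives the aldehyde (C14).

Step 25
Reactants: 33 methyl 13-(trifluoromethylsulfonyloxy)-6α,8α-bis(triethylsilyloxy)-14,15-dinorlabd-13(16)-en-18-oate, 38 2-[(2S)-3-methyl-5-oxo-2,5-dihydrofuran-2-yl]acetaldehyde
Product: 39 methyl (14RS)-14-hydroxy-15-[(2S)-3-methyl-5-oxo-2,5-dihydrofuran-2-yl]-6α,8α-bis(triethylsilyloxy)labd-13(16)-en-18-oate
Conditions: CrCl2 (6 equiv), NiCl2 (2 mol%), degassed DMF, rt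
Reagents that add atoms: none
Why: Nozaki–Hiyama–Kishi reaction; the alkenylchromium species from the enol triflate adds chemoselectively to the aldehyde in the presence of lactone, ester and silyl ethers and forms C13–C14; C14 forms as a mixture and is set in steps 26 and 27.

Step 26
Reactants: 39 methyl (14RS)-14-hydroxy-15-[(2S)-3-methyl-5-oxo-2,5-dihydrofuran-2-yl]-6α,8α-bis(triethylsilyloxy)labd-13(16)-en-18-oate
Product: 40 methyl 15-[(2S)-3-methyl-5-oxo-2,5-dihydrofuran-2-yl]-14-oxo-6α,8α-bis(triethylsilyloxy)labd-13(16)-en-18-oate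
Conditions: Dess–Martin periodinane, NaHCO3, CH2Cl2, 0 °C
Reagents that add atoms: none
Why: Dess–Martin oxidation of the only free hydroxyl under buffered conditions gives the α-methylene ketone without β-elimination of the butenolide oxygen.

Step 27
Reactants: 40 methyl 15-[(2S)-3-methyl-5-oxo-2,5-dihydrofuran-2-yl]-14-oxo-6α,8α-bis(triethylsilyloxy)labd-13(16)-en-18-oate
Product: 41 methyl (14R)-14-hydroxy-15-[(2S)-3-methyl-5-oxo-2,5-dihydrofuran-2-yl]-6α,8α-bis(triethylsilyloxy)labd-13(16)-en-18-oate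
Conditions: (S)-Me-CBS (1 equiv), catecholborane, toluene, −78 °C
Reagents that add atoms: none
Why: Corey–Bakshi–Shibata 1,2-reduction with the α-substituted vinyl group as the large substituent, so the (S)-catalyst should give the 14R alcohol under reagent control.

Step 28
Reactants: 42 2,3-dimethylbut-2-ene
Product: 43 2-hydroperoxy-2-methoxypropane
Conditions: O3, CH2Cl2/MeOH, −78 °C
Reagents that add atoms: ozone, [O-][O+]=O; methanol, CO
Why: Ozonolysis by the Criegee mechanism; methanol traps the carbonyl oxide as the α-methoxy hydroperoxide, a ketal-protected equivalent of hydrogen peroxide.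

Step 29
Reactants: 41 methyl (14R)-14-hydroxy-15-[(2S)-3-methyl-5-oxo-2,5-dihydrofuran-2-yl]-6α,8α-bis(triethylsilyloxy)labd-13(16)-en-18-oate, 43 2-hydroperoxy-2-methoxypropane
Product: 46 methyl (14S)-14-[(2-methoxypropan-2-yl)peroxy]-15-[(2S)-3-methyl-5-oxo-2,5-dihydrofuran-2-yl]-6α,8α-bis(triethylsilyloxy)labd-13(16)-en-18-oate, via mesylate 44 (not isolated), via cesium peroxide 45 (not isolated)
Conditions: MsCl, Et3N, CH2Cl2, −40 °C; then 43, CsOH·H2O, DMF, −20 to 0 °C
Reagents that add atoms: none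
Why: SN2 displacement of the secondary allylic sulfonate by a peroxide anion inverts C14 from R to S; the ketal-capped peroxide cannot add to the butenolide, and the hydroxide-free medium spares the lactone and C5′.

Step 30
Reactants: 46 methyl (14S)-14-[(2-methoxypropan-2-yl)peroxy]-15-[(2S)-3-methyl-5-oxo-2,5-dihydrofuran-2-yl]-6α,8α-bis(triethylsilyloxy)labd-13(16)-en-18-oate
Product: 47 methyl (14S)-14-hydroperoxy-6α,8α-dihydroxy-15-[(2S)-3-methyl-5-oxo-2,5-dihydrofuran-2-yl]labd-13(16)-en-18-oate (CNP0324515.1)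
Conditions: HF (48% aq), MeCN, 0 °C
Reagents that add atoms: none
Why: Dilute aqueous HF cleaves both triethylsilyl ethers and hydrolyses the peroxyketal to the hydroperoxide; no stereocentre is touched, and the acid is too weak at 0 °C for Hock cleavage or relactonisation.

**Compound list**

1 | 4-methylpent-3-en-1-ol | CC(C)=CCCO | starting material
2 | benzyl 4-methylpent-3-enyl ether | CC(C)=CCCOCc1ccccc1 | intermediate
3 | (E)-5-(benzyloxy)-2-methylpent-2-en-1-ol | OC/C(C)=C/CCOCc1ccccc1 | intermediate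
4 | (E)-5-(benzyloxy)-2-methylpent-2-enyl methanesulfonate (not isolated) | CS(=O)(=O)OC/C(C)=C/CCOCc1ccccc1 | intermediate
5 | benzyl (E)-5-chloro-4-methylpent-3-enyl ether | ClC/C(C)=C/CCOCc1ccccc1 | intermediate
6 | 5-chloropent-1-yne | C#CCCCCl | starting material
7 | (E)-(5-chloro-2-methylpent-1-enyl)dimethylalane (not isolated) | C[Al](C)/C=C(C)/CCCCl | intermediate
8 | (E)-6-chloro-3-methylhex-2-en-1-ol | OC/C=C(C)/CCCCl | intermediate
9 | (E)-6-chloro-3-methylhex-2-enal | O=C/C=C(C)/CCCCl | intermediate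
10 | [(E)-5-(benzyloxy)-2-methylpent-2-enyl]barium chloride (not isolated) | Cl[Ba]C/C(C)=C/CCOCc1ccccc1 | intermediate
11 | rac-(4E,8E)-11-(benzyloxy)-1-chloro-4,8-dimethylundeca-4,8-dien-6-ol | ClCCC/C(C)=C/C(O)C/C(C)=C/CCOCc1ccccc1 | intermediate
12 | (4E,8E)-11-(benzyloxy)-1-chloro-4,8-dimethylundeca-4,8-dien-6-one | ClCCC/C(C)=C/C(=O)C/C(C)=C/CCOCc1ccccc1 | intermediate
13 | (4E,6S,8E)-11-(benzyloxy)-1-chloro-4,8-dimethylundeca-4,8-dien-6-ol | ClCCC/C(C)=C/[C@@H](O)C/C(C)=C/CCOCc1ccccc1 | intermediate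
14 | (4E,6S,8E)-11-(benzyloxy)-6-(tert-butyldimethylsilyloxy)-1-chloro-4,8-dimethylundeca-4,8-diene | ClCCC/C(C)=C/[C@@H](O[Si](C)(C)C(C)(C)C)C/C(C)=C/CCOCc1ccccc1 | intermediate
15 | dimethyl malonate | COC(=O)CC(=O)OC | starting material
16 | sodium dimethyl malonate (not isolated) | [Na+].COC(=O)[CH-]C(=O)OC | intermediate
17 | dimethyl 2-[(4E,6S,8E)-11-(benzyloxy)-6-(tert-butyldimethylsilyloxy)-4,8-dimethylundeca-4,8-dienyl]malonate | COC(=O)C(C(=O)OC)CCC/C(C)=C/[C@@H](O[Si](C)(C)C(C)(C)C)C/C(C)=C/CCOCc1ccccc1 | intermediate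
18 | dimethyl 12-(benzyloxy)-6α-(tert-butyldimethylsilyloxy)-13,14,15,16-tetranorlabd-8(17)-ene-18,19-dioate (trans-decalin; 5α-H, 9α-H, 10β-methyl) | c1ccccc1COCC[C@@H]1[C@@]2(C)CCCC(C(=O)OC)(C(=O)OC)[C@@H]2[C@@H](O[Si](C)(C)C(C)(C)C)CC1=C | intermediate
19 | dimethyl 12-(benzyloxy)-6α-hydroxy-13,14,15,16-tetranorlabd-8(17)-ene-18,19-dioate (as its alkoxide; not isolated) | c1ccccc1COCC[C@@H]1[C@@]2(C)CCCC(C(=O)OC)(C(=O)OC)[C@@H]2[C@@H](O)CC1=C | intermediate
20 | methyl 12-(benzyloxy)-13,14,15,16-tetranorlabd-8(17)-en-18,6α-olid-19-oate (γ-lactone C18 to O6; 4β ester) | c1ccccc1COCC[C@@H]1[C@@]2(C)CCC[C@]3(C(=O)OC)[C@@H]2[C@@H](OC3=O)CC1=C | intermediate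
21 | 12-(benzyloxy)-13,14,15,16,19-pentanorlabd-8(17)-en-18,6α-olide (4β-H) | c1ccccc1COCC[C@@H]1[C@@]2(C)CCC[C@@H]3[C@@H]2[C@@H](OC3=O)CC1=C | intermediate
22 | lithium C4=C18 enolate of 21 (not isolated) | c1ccccc1COCC[C@@H]1[C@@]2(C)CCCC3=C([O-])O[C@H]([C@H]23)CC1=C.[Li+] | intermediate
23 | 12-(benzyloxy)-13,14,15,16-tetranorlabd-8(17)-en-18,6α-olide (4β-methyl) | c1ccccc1COCC[C@@H]1[C@@]2(C)CCC[C@]3(C)[C@@H]2[C@@H](OC3=O)CC1=C | intermediate
24 | 12-(benzyloxy)-8α-hydroxy-13,14,15,16-tetranorlabdan-18,6α-olide | c1ccccc1COCC[C@@H]1[C@@]2(C)CCC[C@]3(C)[C@@H]2[C@@H](OC3=O)C[C@@]1(C)O | intermediate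
25 | potassium 12-(benzyloxy)-6α,8α-dihydroxy-13,14,15,16-tetranorlabdan-18-oate (not isolated) | c1ccccc1COCC[C@@H]1[C@@]2(C)CCC[C@@](C)(C(=O)[O-])[C@@H]2[C@@H](O)C[C@@]1(C)O.[K+] | intermediate
26 | methyl 12-(benzyloxy)-6α,8α-dihydroxy-13,14,15,16-tetranorlabdan-18-oate | c1ccccc1COCC[C@@H]1[C@@]2(C)CCC[C@@](C)(C(=O)OC)[C@@H]2[C@@H](O)C[C@@]1(C)O | intermediate
27 | methyl 12-(benzyloxy)-6α,8α-bis(triethylsilyloxy)-13,14,15,16-tetranorlabdan-18-oate | c1ccccc1COCC[C@@H]1[C@@]2(C)CCC[C@@](C)(C(=O)OC)[C@@H]2[C@@H](O[Si](CC)(CC)CC)C[C@@]1(C)O[Si](CC)(CC)CC | intermediate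
28 | methyl 12-hydroxy-6α,8α-bis(triethylsilyloxy)-13,14,15,16-tetranorlabdan-18-oate | OCC[C@@H]1[C@@]2(C)CCC[C@@](C)(C(=O)OC)[C@@H]2[C@@H](O[Si](CC)(CC)CC)C[C@@]1(C)O[Si](CC)(CC)CC | intermediate
29 | methyl 12-iodo-6α,8α-bis(triethylsilyloxy)-13,14,15,16-tetranorlabdan-18-oate | ICC[C@@H]1[C@@]2(C)CCC[C@@](C)(C(=O)OC)[C@@H]2[C@@H](O[Si](CC)(CC)CC)C[C@@]1(C)O[Si](CC)(CC)CC | intermediate
30 | C12 alkylzinc iodide from 29 (not isolated) | I[Zn]CC[C@@H]1[C@@]2(C)CCC[C@@](C)(C(=O)OC)[C@@H]2[C@@H](O[Si](CC)(CC)CC)C[C@@]1(C)O[Si](CC)(CC)CC | intermediate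
31 | methyl 13-oxo-6α,8α-bis(triethylsilyloxy)-14,15-dinorlabdan-18-oate | CC(=O)CC[C@@H]1[C@@]2(C)CCC[C@@](C)(C(=O)OC)[C@@H]2[C@@H](O[Si](CC)(CC)CC)C[C@@]1(C)O[Si](CC)(CC)CC | intermediate
32 | lithium C13=C16 enolate of 31 (not isolated) | [Li+].[O-]C(=C)CC[C@@H]1[C@@]2(C)CCC[C@@](C)(C(=O)OC)[C@@H]2[C@@H](O[Si](CC)(CC)CC)C[C@@]1(C)O[Si](CC)(CC)CC | intermediate
33 | methyl 13-(trifluoromethylsulfonyloxy)-6α,8α-bis(triethylsilyloxy)-14,15-dinorlabd-13(16)-en-18-oate | C=C(OS(=O)(=O)C(F)(F)F)CC[C@@H]1[C@@]2(C)CCC[C@@](C)(C(=O)OC)[C@@H]2[C@@H](O[Si](CC)(CC)CC)C[C@@]1(C)O[Si](CC)(CC)CC | intermediate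
34 | 5-hydroxy-4-methylfuran-2(5H)-one | CC1=CC(=O)OC1O | starting material
35 | methyl (Z)-3-methyl-4-oxobut-2-enoate | O=C/C(C)=C\C(=O)OC | intermediate
36 | methyl (2Z,4S)-4-hydroxy-3-methylhepta-2,6-dienoate (as its borinate; not isolated) | C=CC[C@H](O)/C(C)=C\C(=O)OC | intermediate
37 | (5S)-5-allyl-4-methylfuran-2(5H)-one | C=CC[C@@H]1OC(=O)C=C1C | intermediate
38 | 2-[(2S)-3-methyl-5-oxo-2,5-dihydrofuran-2-yl]acetaldehyde | O=CC[C@@H]1OC(=O)C=C1C | intermediate
39 | methyl (14RS)-14-hydroxy-15-[(2S)-3-methyl-5-oxo-2,5-dihydrofuran-2-yl]-6α,8α-bis(triethylsilyloxy)labd-13(16)-en-18-oate | C=C(CC[C@@H]1[C@@]2(C)CCC[C@@](C)(C(=O)OC)[C@@H]2[C@@H](O[Si](CC)(CC)CC)C[C@@]1(C)O[Si](CC)(CC)CC)C(O)C[C@@H]1OC(=O)C=C1C | intermediate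
40 | methyl 15-[(2S)-3-methyl-5-oxo-2,5-dihydrofuran-2-yl]-14-oxo-6α,8α-bis(triethylsilyloxy)labd-13(16)-en-18-oate | C=C(CC[C@@H]1[C@@]2(C)CCC[C@@](C)(C(=O)OC)[C@@H]2[C@@H](O[Si](CC)(CC)CC)C[C@@]1(C)O[Si](CC)(CC)CC)C(=O)C[C@@H]1OC(=O)C=C1C | intermediate
41 | methyl (14R)-14-hydroxy-15-[(2S)-3-methyl-5-oxo-2,5-dihydrofuran-2-yl]-6α,8α-bis(triethylsilyloxy)labd-13(16)-en-18-oate | C=C(CC[C@@H]1[C@@]2(C)CCC[C@@](C)(C(=O)OC)[C@@H]2[C@@H](O[Si](CC)(CC)CC)C[C@@]1(C)O[Si](CC)(CC)CC)[C@@H](C[C@@H]1OC(=O)C=C1C)O | intermediate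
42 | 2,3-dimethylbut-2-ene | CC(C)=C(C)C | starting material
43 | 2-hydroperoxy-2-methoxypropane | COC(C)(C)OO | intermediate
44 | (14R)-14-methanesulfonate of 41 (not isolated) | C=C(CC[C@@H]1[C@@]2(C)CCC[C@@](C)(C(=O)OC)[C@@H]2[C@@H](O[Si](CC)(CC)CC)C[C@@]1(C)O[Si](CC)(CC)CC)[C@@H](C[C@@H]1OC(=O)C=C1C)OS(C)(=O)=O | intermediate
45 | cesium 2-methoxypropan-2-yl peroxide (not isolated) | [Cs+].COC(C)(C)O[O-] | intermediate
46 | methyl (14S)-14-[(2-methoxypropan-2-yl)peroxy]-15-[(2S)-3-methyl-5-oxo-2,5-dihydrofuran-2-yl]-6α,8α-bis(triethylsilyloxy)labd-13(16)-en-18-oate | C=C(CC[C@@H]1[C@@]2(C)CCC[C@@](C)(C(=O)OC)[C@@H]2[C@@H](O[Si](CC)(CC)CC)C[C@@]1(C)O[Si](CC)(CC)CC)[C@H](C[C@@H]1OC(=O)C=C1C)OOC(C)(C)OC | intermediate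
47 | methyl (14S)-14-hydroperoxy-6α,8α-dihydroxy-15-[(2S)-3-methyl-5-oxo-2,5-dihydrofuran-2-yl]labd-13(16)-en-18-oate (CNP0324515.1) | C=C(CC[C@@H]1[C@@]2(C)CCC[C@@](C)(C(=O)OC)[C@@H]2[C@@H](O)C[C@@]1(C)O)[C@H](C[C@@H]1OC(=O)C=C1C)OO | target

**Totals and risks**

Total step count: 30. Longest linear sequence: 24 steps (steps 1–3, 6–21, 25–27, 29, 30).

Steps most likely to fail:

Step 11. The monocyclic C10 radical may be oxidised before ring B closes, the silyl ether may be lost in warm acetic acid, or facial control at C5 may be poor. The fallback sets out from 17. Iodination of the malonate (NaH, N-iodosuccinimide, THF) would give the α-iodomalonate F1. An iodine-atom-transfer radical bicyclisation under neutral conditions (hexabutylditin cat., visible light, benzene) would close both rings in the same 6-endo sense and give the tertiary C8 iodide F2. Elimination with DBU toward the methyl hydrogens would return to the route at 18.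

Step 29. The allylic mesylate may ionise with loss of configuration, the peroxide may attack C16 in SN2′ fashion, or the base may epimerise C5′. The fallback sets out from 39 and needs neither C14 epimer in particular. A Mitsunobu reaction with 2-nitrobenzenesulfonylhydrazide (PPh3, diethyl azodicarboxylate, −30 °C) would give the sulfonylhydrazine adduct F6. On warming it would lose sulfinic acid to the allylic diazene F7, which loses N2 with 1,3-transposition to the (13E)-alkene F8. A Schenck ene reaction (O2, tetraphenylporphyrin, visible light, CH2Cl2, 0 °C) should take hydrogen from the C16 methyl on the more crowded side of the alkene and give the hydroperoxide F9, to be separated by chromatography from its C14 epimer and the tertiary C13 regioisomer. The conditions of step 30 then return to the route at 47.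

Step 6. The organobarium reagent may form incompletely, couple with its own chloride, or lose α-selectivity. The fallback sets out from 5. Sodium benzenesulfinate (DMF) would give the allylic sulfone F3. Lithiation (n-BuLi, THF, −78 °C) and addition to 9 at the sulfone-bearing carbon would give the β-hydroxy sulfone F4. Dess–Martin oxidation to the β-keto sulfone F5 and reductive desulfonylation (SmI2, THF/MeOH, −78 °C) with kinetic α-protonation would return to the route at 12.

**Further compounds**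

F1 | step 11 | dimethyl 2-iodo-2-[(4E,6S,8E)-11-(benzyloxy)-6-(tert-butyldimethylsilyloxy)-4,8-dimethylundeca-4,8-dienyl]malonate | COC(=O)C(I)(C(=O)OC)CCC/C(C)=C/[C@@H](O[Si](C)(C)C(C)(C)C)C/C(C)=C/CCOCc1ccccc1
F2 | step 11 | dimethyl 12-(benzyloxy)-6α-(tert-butyldimethylsilyloxy)-8-iodo-13,14,15,16-tetranorlabdane-18,19-dioate | c1ccccc1COCC[C@@H]1[C@@]2(C)CCCC(C(=O)OC)(C(=O)OC)[C@@H]2[C@@H](O[Si](C)(C)C(C)(C)C)CC1(C)I
F3 | step 6 | benzyl (E)-4-methyl-5-(phenylsulfonyl)pent-3-enyl ether | O=S(=O)(C/C(C)=C/CCOCc1ccccc1)c1ccccc1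
F4 | step 6 | (4E,8E)-11-(benzyloxy)-1-chloro-4,8-dimethyl-7-(phenylsulfonyl)undeca-4,8-dien-6-ol | ClCCC/C(C)=C/C(O)C(/C(C)=C/CCOCc1ccccc1)S(=O)(=O)c1ccccc1
F5 | step 6 | (4E,8E)-11-(benzyloxy)-1-chloro-4,8-dimethyl-7-(phenylsulfonyl)undeca-4,8-dien-6-one | ClCCC/C(C)=C/C(=O)C(/C(C)=C/CCOCc1ccccc1)S(=O)(=O)c1ccccc1
F6 | step 29 | methyl 14-[1-(2-nitrophenylsulfonyl)hydrazinyl]-15-[(2S)-3-methyl-5-oxo-2,5-dihydrofuran-2-yl]-6α,8α-bis(triethylsilyloxy)labd-13(16)-en-18-oate | C=C(CC[C@@H]1[C@@]2(C)CCC[C@@](C)(C(=O)OC)[C@@H]2[C@@H](O[Si](CC)(CC)CC)C[C@@]1(C)O[Si](CC)(CC)CC)C(C[C@@H]1OC(=O)C=C1C)N(N)S(=O)(=O)c1ccccc1[N+](=O)[O-]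
F7 | step 29 | methyl 14-diazenyl-15-[(2S)-3-methyl-5-oxo-2,5-dihydrofuran-2-yl]-6α,8α-bis(triethylsilyloxy)labd-13(16)-en-18-oate | C=C(CC[C@@H]1[C@@]2(C)CCC[C@@](C)(C(=O)OC)[C@@H]2[C@@H](O[Si](CC)(CC)CC)C[C@@]1(C)O[Si](CC)(CC)CC)C(C[C@@H]1OC(=O)C=C1C)N=N
F8 | step 29 | methyl (13E)-15-[(2S)-3-methyl-5-oxo-2,5-dihydrofuran-2-yl]-6α,8α-bis(triethylsilyloxy)labd-13-en-18-oate | C/C(CC[C@@H]1[C@@]2(C)CCC[C@@](C)(C(=O)OC)[C@@H]2[C@@H](O[Si](CC)(CC)CC)C[C@@]1(C)O[Si](CC)(CC)CC)=C\C[C@@H]1OC(=O)C=C1C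
F9 | step 29 | methyl (14S)-14-hydroperoxy-15-[(2S)-3-methyl-5-oxo-2,5-dihydrofuran-2-yl]-6α,8α-bis(triethylsilyloxy)labd-13(16)-en-18-oate | C=C(CC[C@@H]1[C@@]2(C)CCC[C@@](C)(C(=O)OC)[C@@H]2[C@@H](O[Si](CC)(CC)CC)C[C@@]1(C)O[Si](CC)(CC)CC)[C@H](C[C@@H]1OC(=O)C=C1C)OO
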